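**Plan**
Cuts, in retrosynthetic order: the O–CH3 and three O–benzyl bonds; C4a–C5 and C6–C7 of ring A; the C8–O bond to ring B; the malonyl C–C and C–O bonds of a second pyrone; the butyl–CH2 bond of the pentyl chain. Ring B goes back to olivetolic acid.
Enabling feature: ring A (C4a, C5, C6, C7, C8, C8a) shares the C4a–C8a bond with the 3-pentylpyranone, so C7, C8, C8a and C4a can be stored as the diene of a second 2-pyrone whose O–C(=O) unit bridges C4a and C7. In that ring C8a bears the C1 carbonyl, which makes C4a the electrophilic terminus. C8 is a vinylogous acyl carbon, so it accepts the crowded ring B phenol by addition–elimination.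
Forward order: the pyranone ring is bought as triacetic lactone and chain-extended. The second pyrone is closed with malonyl dichloride and its C8 chloride is exchanged for the ring B phenol. Ring A is closed last by [4+2] addition of 1,1-dimethoxyethene with loss of CO2 and methanol, and one global deprotection follows.
Stereochemistry: the target has no stereocentre, and the two bridgeheads of the cycloadduct disappear on aromatisation.

Key step: step 8

Remark: C1–C8a are the isocoumarin positions of the target and label the same atoms in the bis-pyrones; ring B compounds are named with benzoate numbering.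

Step 1
Reactants: 1 4-hydroxy-6-methyl-2H-pyran-2-one (triacetic lactone)
Product: 3 4-hydroxy-6-pentyl-2H-pyran-2-one, via dilithio dianion 2 (not isolated)
Conditions: LiN(iPr)2 (2.3 equiv), THF–DMPU, −78 °C; n-BuI (1.1 equiv), −78 °C → rt; aq HCl
Reagents that add atoms: 1-iodobutane CCCCI
Why: Double deprotonation gives the O,C-dianion, whose carbanion at the C6 methyl group is the more reactive site and displaces iodide from the primary halide (dianion alkylation of triacetic lactone, SN2).

Step 2
Reactants: 3 4-hydroxy-6-pentyl-2H-pyran-2-one; 4 malonyl dichloride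
Product: 5 4-hydroxy-7-pentyl-2H,5H-pyrano[4,3-b]pyran-2,5-dione
Conditions: 4 (1.1 equiv), CF3CO2H, reflux
Reagents that add atoms: none
Why: The bis-acid chloride acylates the nucleophilic C3 and the 4-OH of the hydroxypyrone in turn (the C-acylation/O-acylation annulation known for triacetic lactone), which closes the second pyrone as its 4-hydroxy tautomer.

Step 3
Reactants: 5 4-hydroxy-7-pentyl-2H,5H-pyrano[4,3-b]pyran-2,5-dione
Product: 6 4-chloro-7-pentyl-2H,5H-pyrano[4,3-b]pyran-2,5-dione
Conditions: POCl3 (neat), 90 °C; evaporate, cold aqueous work-up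
Reagents that add atoms: phosphoryl chloride O=P(Cl)(Cl)Cl
Why: The vinylogous acid OH is phosphorylated and then displaced by chloride, the deoxychlorination routinely used on 4-hydroxy-2-pyrones, 4-hydroxycoumarins and their pyrano-fused analogues.

Step 4
Reactants: 7 olivetolic acid (2,4-dihydroxy-6-pentylbenzoic acid)
Product: 8 benzyl 2,4-bis(benzyloxy)-6-pentylbenzoate
Conditions: BnBr (3.5 equiv), K2CO3 (4 equiv), DMF, 60 °C
Reagents that add atoms: benzyl bromide BrCc1ccccc1
Why: Carboxylate alkylation and Williamson etherification of both phenols occur in one operation, and warming brings in the hydrogen-bonded 2-OH.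

Step 5
Reactants: 8 benzyl 2,4-bis(benzyloxy)-6-pentylbenzoate
Product: 10 benzyl 4,6-bis(benzyloxy)-3-formyl-2-pentylbenzoate, via aryl iminium salt 9 (not isolated)
Conditions: POCl3 (3 equiv), DMF, 0 → 80 °C; then H2O
Reagents that add atoms: N,N-dimethylformamide CN(C)C=O; water O
Why: Vilsmeier–Haack formylation goes to the free position that is ortho to one benzyloxy group and para to the other, the usual site in resorcinol diethers, because the only other free position lies between two alkoxy groups.

Step 6
Reactants: 10 benzyl 4,6-bis(benzyloxy)-3-formyl-2-pentylbenzoate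
Product: 12 benzyl 4,6-bis(benzyloxy)-3-hydroxy-2-pentylbenzoate, via aryl formate 11 (not isolated)
Conditions: mCPBA, CH2Cl2, 0 °C → rt; crude 11, K2CO3 (0.2 equiv), MeOH, 0 °C, N2
Reagents that add atoms: 3-chloroperoxybenzoic acid O=C(OO)c1cccc(Cl)c1
Why: In the Baeyer–Villiger (Dakin-type) oxidation the aryl group, enriched by ortho and para alkoxy donors, migrates to oxygen, and the formate is then methanolysed while the doubly ortho-substituted benzyl ester is too hindered to exchange.

Step 7
Reactants: 6 4-chloro-7-pentyl-2H,5H-pyrano[4,3-b]pyran-2,5-dione; 12 benzyl 4,6-bis(benzyloxy)-3-hydroxy-2-pentylbenzoate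
Product: 13 benzyl 4,6-bis(benzyloxy)-3-[(2,5-dioxo-7-pentyl-2H,5H-pyrano[4,3-b]pyran-4-yl)oxy]-2-pentylbenzoate
Conditions: Cs2CO3 (1.2 equiv), 4 Å MS, MeCN, 0 °C → rt
Reagents that add atoms: none
Why: The phenoxide adds to the chlorine-bearing β-carbon of the unsaturated lactone and chloride leaves (vinylogous acyl substitution, known for phenols with 4-halo-2-pyrones and 4-chlorocoumarins), and only this site makes the addition irreversible.

Step 8
Reactants: 13 benzyl 4,6-bis(benzyloxy)-3-[(2,5-dioxo-7-pentyl-2H,5H-pyrano[4,3-b]pyran-4-yl)oxy]-2-pentylbenzoate; 14 1,1-dimethoxyethene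
Product: 17 benzyl 4,6-bis(benzyloxy)-3-[(6-methoxy-1-oxo-3-pentyl-1H-isochromen-8-yl)oxy]-2-pentylbenzoate, via bridged lactone 15 (not isolated), via dihydroarene ketal 16 (not isolated)
Conditions: 14 (6 equiv), toluene, sealed tube, 120 °C
Reagents that add atoms: none
Why: Proposed new method: the aryloxy-bearing ring of 13 is a 2-pyrone whose position 5 (C8a) carries the C1 carbonyl, so the nucleophilic CH2 of 14 should bond to the doubly activated fusion carbon C4a while the acetal carbon bonds to the unsubstituted C7, in an asynchronous inverse-demand [4+2] addition that gives the bridged lactone 15. Retro-[4+2] expulsion of CO2 from 15 leaves the 6,6-dimethoxy-5,6-dihydro compound 16, and 1,2-loss of methanol across C5–C6 aromatises it to 17. Ring A is therefore closed by an intermolecular [4+2] cycloaddition that forms C4a–C5 and C6–C7 together, and the closest known reaction type is the Diels–Alder, decarboxylation and dealcoholation sequence of 2-pyrone-5-carboxylates with ketene acetals, which gives 4-alkoxybenzoates. The two bridgehead stereocentres of 15 form as a racemate, are tied to each other by the bicycle and vanish on aromatisation, so nothing has to be controlled. The step needs the right ring and the right orientation: the pentyl-bearing pyrone has no 5-acyl group and would have to react through two fully substituted termini (C3 and C8a), and the polarity of 14 fits only the pairing of CH2 with C4a, which places the methoxy group at C6. C8 stays sp2 throughout, so the aryloxy group cannot be eliminated, but as a donor it slows the addition, hence the excess of 14 and the heating.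

Step 9
Reactants: 17 benzyl 4,6-bis(benzyloxy)-3-[(6-methoxy-1-oxo-3-pentyl-1H-isochromen-8-yl)oxy]-2-pentylbenzoate
Product: 18 4,6-dihydroxy-3-[(6-hydroxy-1-oxo-3-pentyl-1H-isochromen-8-yl)oxy]-2-pentylbenzoic acid (CNP0439913.0)
Conditions: BBr3 (10 equiv), C6HMe5 (6 equiv), CH2Cl2, −78 °C → rt; ice–water
Reagents that add atoms: none
Why: BBr3 cleaves every sp3 C–O bond (the methyl ether, two benzyl ethers and the benzyl ester) while pentamethylbenzene traps the benzyl cations, and the diaryl ether and the enol lactone are left alone because they have only sp2 C–O bonds.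

**Compound list**
1 | 4-hydroxy-6-methyl-2H-pyran-2-one (triacetic lactone) | CC1=CC(O)=CC(=O)O1 | starting material
2 | dilithio O,C-dianion of 1 | [Li+].[Li+].[CH2-]C1=CC([O-])=CC(=O)O1 | intermediate
3 | 4-hydroxy-6-pentyl-2H-pyran-2-one | CCCCCC1=CC(O)=CC(=O)O1 | intermediate
4 | malonyl dichloride | O=C(Cl)CC(=O)Cl | starting material
5 | 4-hydroxy-7-pentyl-2H,5H-pyrano[4,3-b]pyran-2,5-dione | CCCCCC1=CC2=C(C(=O)O1)C(O)=CC(=O)O2 | intermediate
6 | 4-chloro-7-pentyl-2H,5H-pyrano[4,3-b]pyran-2,5-dione | CCCCCC1=CC2=C(C(=O)O1)C(Cl)=CC(=O)O2 | intermediate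
7 | olivetolic acid | CCCCCc1cc(O)cc(O)c1C(=O)O | starting material
8 | benzyl 2,4-bis(benzyloxy)-6-pentylbenzoate | CCCCCc1cc(OCc2ccccc2)cc(OCc2ccccc2)c1C(=O)OCc1ccccc1 | intermediate
9 | N,N-dimethyl aryl iminium dichlorophosphate (CH=NMe2+ in place of the later formyl group) | CCCCCc1c(C=[N+](C)C)c(OCc2ccccc2)cc(OCc2ccccc2)c1C(=O)OCc1ccccc1.[O-]P(=O)(Cl)Cl | intermediate
10 | benzyl 4,6-bis(benzyloxy)-3-formyl-2-pentylbenzoate | CCCCCc1c(C=O)c(OCc2ccccc2)cc(OCc2ccccc2)c1C(=O)OCc1ccccc1 | intermediate
11 | benzyl 4,6-bis(benzyloxy)-3-(formyloxy)-2-pentylbenzoate | CCCCCc1c(OC=O)c(OCc2ccccc2)cc(OCc2ccccc2)c1C(=O)OCc1ccccc1 | intermediate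
12 | benzyl 4,6-bis(benzyloxy)-3-hydroxy-2-pentylbenzoate (ring B phenol) | CCCCCc1c(O)c(OCc2ccccc2)cc(OCc2ccccc2)c1C(=O)OCc1ccccc1 | intermediate
13 | benzyl 4,6-bis(benzyloxy)-3-[(2,5-dioxo-7-pentyl-2H,5H-pyrano[4,3-b]pyran-4-yl)oxy]-2-pentylbenzoate | CCCCCC1=CC2=C(C(=O)O1)C(Oc3c(OCc4ccccc4)cc(OCc4ccccc4)c(C(=O)OCc4ccccc4)c3CCCCC)=CC(=O)O2 | intermediate
14 | 1,1-dimethoxyethene | C=C(OC)OC | starting material
15 | bridged lactone cycloadduct: C4a and C7 joined by the new C5H2–C6(OMe)2 bridge and by the old O–C(=O) bridge, C8=C8a double bond (racemic, one enantiomer drawn) | CCCCCC1=C[C@@]23CC(OC)(OC)[C@@H](C(=O)O2)C(Oc4c(OCc5ccccc5)cc(OCc5ccccc5)c(C(=O)OCc5ccccc5)c4CCCCC)=C3C(=O)O1 | intermediate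
16 | benzyl 4,6-bis(benzyloxy)-3-[(6,6-dimethoxy-1-oxo-3-pentyl-5,6-dihydro-1H-isochromen-8-yl)oxy]-2-pentylbenzoate | CCCCCC1=CC2=C(C(=O)O1)C(Oc3c(OCc4ccccc4)cc(OCc4ccccc4)c(C(=O)OCc4ccccc4)c3CCCCC)=CC(OC)(OC)C2 | intermediate
17 | benzyl 4,6-bis(benzyloxy)-3-[(6-methoxy-1-oxo-3-pentyl-1H-isochromen-8-yl)oxy]-2-pentylbenzoate | CCCCCc1cc2cc(OC)cc(Oc3c(OCc4ccccc4)cc(OCc4ccccc4)c(C(=O)OCc4ccccc4)c3CCCCC)c2c(=O)o1 | intermediate
18 | 4,6-dihydroxy-3-[(6-hydroxy-1-oxo-3-pentyl-1H-isochromen-8-yl)oxy]-2-pentylbenzoic acid (CNP0439913.0) | CCCCCc1cc2cc(O)cc(Oc3c(O)cc(O)c(C(=O)O)c3CCCCC)c2c(=O)o1 | target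

**Totals**
Total steps: 9. Longest linear sequence: 6 (steps 1, 2, 3, 7, 8, 9 or steps 4, 5, 6, 7, 8, 9).

**Steps most likely to fail**

Step 8.
- What may go wrong: the donor aryloxy group, and a ring B that stands perpendicular over both faces next to C7, may slow the cycloaddition until the ketene acetal oligomerises. The acetal may also act as a plain nucleophile, giving conjugate addition with pyrone ring opening or displacement of the aryloxide at C8.
- Fallback: it uses known reactions only, sets out from 12 and returns at 17, and takes ring A from an aromatic building block. Bought 3-bromo-5-fluoroanisole is lithiated between the two halogens (LiN(iPr)2, THF, −78 °C) and quenched with DMF to give 2-bromo-6-fluoro-4-methoxybenzaldehyde F1. Phenol 12 displaces the fluoride ortho to the formyl group (SNAr; K2CO3, DMF, 90 °C) to give benzyl 4,6-bis(benzyloxy)-3-(3-bromo-2-formyl-5-methoxyphenoxy)-2-pentylbenzoate F2. Sonogashira coupling with hept-1-yne (PdCl2(PPh3)2, CuI, Et3N, 60 °C) gives benzyl 4,6-bis(benzyloxy)-3-[2-formyl-3-(hept-1-yn-1-yl)-5-methoxyphenoxy]-2-pentylbenzoate F3. Pinnick oxidation (NaClO2, NaH2PO4, 2-methylbut-2-ene, tBuOH–H2O) gives 2-{4,6-bis(benzyloxy)-3-[(benzyloxy)carbonyl]-2-pentylphenoxy}-6-(hept-1-yn-1-yl)-4-methoxybenzoic acid F4. A 6-endo-dig cycloisomerisation catalysed by AuCl(PPh3)/AgOTf in CH2Cl2 then closes the pyranone to 17.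

Step 7.
- What may go wrong: the phenoxide, slowed by its two ortho substituents, may attack the lactone carbonyls or the other electrophilic ring carbons and open the base-sensitive bis-pyrone faster than it displaces chloride.
- Fallback: it sets out from 6 and 12, returns at 17, and inverts the order of ether formation and ring A construction. Chloride 6, a poorer donor-substituted and thus more electrophilic diene, is heated with 14 in toluene to give 8-chloro-6-methoxy-3-pentyl-1H-isochromen-1-one F5. This base-stable aryl chloride, activated by the ortho lactone carbonyl and flanked by only one substituent, is joined to 12 by palladium-catalysed diaryl ether coupling (Pd(OAc)2, tBuXPhos, K3PO4, toluene, 100 °C).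

Step 9.
- What may go wrong: the liberated 2,4-dihydroxybenzoic acid may lose CO2 under the acidic conditions, benzyl cations may alkylate the electron-rich rings, and the C6 methyl ether may be only partly cleaved at temperatures the acid tolerates. C1 may also shift from the enol oxygen to the freed ring B hydroxyl next to the ether bridge.
- Fallback: it sets out from 13, returns at 18, removes the methyl ether from the plan and ends under neutral conditions. Bromoacetaldehyde diethyl acetal is transacetalised with benzyl alcohol (cat. TsOH, ethanol distilled off) to 2-bromo-1,1-bis(benzyloxy)ethane F6. Dehydrobromination with KOtBu in THF gives 1,1-bis(benzyloxy)ethene F7. Compound 13 and F7 undergo the same cycloaddition, with loss of CO2 and benzyl alcohol, to give benzyl 4,6-bis(benzyloxy)-3-{[6-(benzyloxy)-1-oxo-3-pentyl-1H-isochromen-8-yl]oxy}-2-pentylbenzoate F8. Hydrogenolysis (H2, 1 atm, Pd/C, EtOAc) removes all four benzyl groups well before the trisubstituted enol-lactone double bond is touched and gives 18.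

**Further compounds**
F1 | step 8 | 2-bromo-6-fluoro-4-methoxybenzaldehyde | COc1cc(F)c(C=O)c(Br)c1
F2 | step 8 | benzyl 4,6-bis(benzyloxy)-3-(3-bromo-2-formyl-5-methoxyphenoxy)-2-pentylbenzoate | CCCCCc1c(Oc2cc(OC)cc(Br)c2C=O)c(OCc2ccccc2)cc(OCc2ccccc2)c1C(=O)OCc1ccccc1
F3 | step 8 | benzyl 4,6-bis(benzyloxy)-3-[2-formyl-3-(hept-1-yn-1-yl)-5-methoxyphenoxy]-2-pentylbenzoate | CCCCCC#Cc1cc(OC)cc(Oc2c(OCc3ccccc3)cc(OCc3ccccc3)c(C(=O)OCc3ccccc3)c2CCCCC)c1C=O
F4 | step 8 | 2-{4,6-bis(benzyloxy)-3-[(benzyloxy)carbonyl]-2-pentylphenoxy}-6-(hept-1-yn-1-yl)-4-methoxybenzoic acid | CCCCCC#Cc1cc(OC)cc(Oc2c(OCc3ccccc3)cc(OCc3ccccc3)c(C(=O)OCc3ccccc3)c2CCCCC)c1C(=O)O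
F5 | step 7 | 8-chloro-6-methoxy-3-pentyl-1H-isochromen-1-one | CCCCCc1cc2cc(OC)cc(Cl)c2c(=O)o1
F6 | step 9 | 2-bromo-1,1-bis(benzyloxy)ethane | BrCC(OCc1ccccc1)OCc1ccccc1
F7 | step 9 | 1,1-bis(benzyloxy)ethene | C=C(OCc1ccccc1)OCc1ccccc1
F8 | step 9 | benzyl 4,6-bis(benzyloxy)-3-{[6-(benzyloxy)-1-oxo-3-pentyl-1H-isochromen-8-yl]oxy}-2-pentylbenzoate | CCCCCc1cc2cc(OCc3ccccc3)cc(Oc3c(OCc4ccccc4)cc(OCc4ccccc4)c(C(=O)OCc4ccccc4)c3CCCCC)c2c(=O)o1
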